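Ring B is constructed rather than purchased. It carries its side chain (B1) and ring C (B5) in a 1,3 relationship, with the B4 oxygen next to B5 and the B3 oxygen next to B4. This is the substitution of a 2-alkoxy-3-aryl-5-alkylcyclohex-2-enone whose carbonyl carbon is B3. Cutting B1–B2 and B4–B5 leaves an aryl enone that already holds rings A, C and D, and a four-carbon benzyloxy keto ester that delivers B2–B4 with both oxygens differentiated. One Michael–aldol cascade makes both bonds and closes ring B. Loss of the ester, dehydrogenation and one hydrogenolysis complete the tetrol. The enone is assembled from an aryllithium and an unsaturated Weinreb amide.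

Key step: step 7

Labels:
- Ring A is the 3-methoxyphenyl ring tethered to ring B.
- Ring B is the catechol ring with B1 (CH2CH2–ring A), B2 (H), B3 (OH), B4 (OH), B5 (bond to ring C) and B6 (H).
- Ring C is the second catechol ring.
- Ring D is the 3-methoxyphenyl ring tethered to ring C.

Assumption: the biaryl axis has only two ortho substituents other than hydrogen (B4–OH and the chain on ring C) and is taken to rotate freely, so the target has no stereogenic element. Compounds 17, 18 and 19 are racemic and one enantiomer is drawn.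

Step 1
Reactants: 1 3,4-bis(benzyloxy)benzaldehyde
Product: 2 4,5-bis(benzyloxy)-2-bromobenzaldehyde
Conditions: Br2 (1.1 equiv), NaOAc, AcOH, rt
Reagents that add atoms: bromine, BrBr
Why: Electrophilic aromatic bromination goes para to the 3-benzyloxy group (as with other 3,4-dialkoxybenzaldehydes, whose 4-oxygen is tied up in conjugation with the formyl group), and acetate buffers the HBr so that the benzyl ethers survive.

Step 2
Reactants: 2 4,5-bis(benzyloxy)-2-bromobenzaldehyde; 3 (3-methoxybenzyl)triphenylphosphonium chloride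
Product: 5 1,2-bis(benzyloxy)-4-bromo-5-[2-(3-methoxyphenyl)ethenyl]benzene (E/Z mixture), via phosphonium ylide 4 (not isolated)
Conditions: t-BuOK, THF, 0 °C; then 2, 0 °C to rt
Reagents that add atoms: none
Why: Wittig olefination of an aromatic aldehyde with a semi-stabilised benzylic ylide leaves the aryl bromide untouched, and the alkene geometry is irrelevant because the double bond is saturated in the next step.

Step 3
Reactants: 5 1,2-bis(benzyloxy)-4-bromo-5-[2-(3-methoxyphenyl)ethenyl]benzene
Product: 6 1,2-bis(benzyloxy)-4-bromo-5-[2-(3-methoxyphenyl)ethyl]benzene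
Conditions: TsNHNH2 (excess), NaOAc, THF/H2O, reflux
Reagents that add atoms: none
Why: Diimide reduction transfers two hydrogens concertedly to the C=C bond only, so the aryl bromide and the benzyl ethers, which hydrogenation over palladium would attack, are kept.

Step 4
Reactants: 7 3-methoxybenzyl chloride; 8 allylmagnesium bromide
Product: 9 1-(but-3-en-1-yl)-3-methoxybenzene
Conditions: THF/Et2O, 0 °C to reflux
Reagents that add atoms: none
Why: SN2-type coupling of a benzylic chloride with an allyl Grignard reagent is a standard entry to 4-arylbut-1-enes.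

Step 5
Reactants: 9 1-(but-3-en-1-yl)-3-methoxybenzene; 10 N-methoxy-N-methylacrylamide
Product: 11 (E)-N-methoxy-5-(3-methoxyphenyl)-N-methylpent-2-enamide
Conditions: second-generation Grubbs catalyst RuCl2(=CHPh)(PCy3)(SIMes) (5 mol%), 10 (2 equiv), CH2Cl2, 40 °C
Reagents that add atoms: none
Why: Olefin cross-metathesis pairs a terminal alkene that homodimerises reversibly with an electron-poor acrylamide that does not, which funnels material to the cross product and gives the E alkene under thermodynamic control.

Step 6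
Reactants: 6 1,2-bis(benzyloxy)-4-bromo-5-[2-(3-methoxyphenyl)ethyl]benzene; 11 (E)-N-methoxy-5-(3-methoxyphenyl)-N-methylpent-2-enamide
Product: 13 (E)-1-[4,5-bis(benzyloxy)-2-(3-methoxyphenethyl)phenyl]-5-(3-methoxyphenyl)pent-2-en-1-one, via aryllithium 12 (not isolated)
Conditions: n-BuLi (1.05 equiv), THF, −78 °C; then 11, −78 to −20 °C; cold 1 M HCl quench
Reagents that add atoms: n-butyllithium, [Li]CCCC (supplies the lithium of 12 only; none of it remains in 13)
Why: Bromine–lithium exchange at −78 °C outruns any attack on the benzyl ethers, the Weinreb ketone synthesis (1,2-addition of the hard aryllithium) stops at the ketone with the E alkene intact, and the acidic quench keeps the released amine protonated so that it cannot add to the enone.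

Step 7
Reactants: 13 (E)-1-[4,5-bis(benzyloxy)-2-(3-methoxyphenethyl)phenyl]-5-(3-methoxyphenyl)pent-2-en-1-one; 14 ethyl 4-(benzyloxy)-3-oxobutanoate
Product: 17 ethyl trans-3-(benzyloxy)-4-[4,5-bis(benzyloxy)-2-(3-methoxyphenethyl)phenyl]-6-(3-methoxyphenethyl)-2-oxocyclohex-3-ene-1-carboxylate (racemic; 1S,6R enantiomer drawn), via Michael adduct 15 (not isolated), via ketol 16 (not isolated)
Conditions: 14 (1.2 equiv), NaOEt (1.1 equiv), EtOH/THF, 0 °C to reflux; AcOH quench
Reagents that add atoms: none
Why: Ethoxide deprotonates 14 at C2, the carbon between its two carbonyl groups, and this soft enolate adds in conjugate fashion to the β-carbon of 13 (bond B1–B2) to give 1,5-diketone 15; proton transfer then produces a small share of the enolate at the benzyloxymethyl carbon, which attacks the aryl ketone (bond B4–B5) to give ketol 16, and E1cB loss of water gives the tetrasubstituted enone. The closest known reaction type is the Michael–aldol (Robinson-type) annulation of chalcones and related aryl enones with acetoacetic esters, which gives 6-carbethoxy-3,5-disubstituted cyclohex-2-enones. Ring B closes in a 6-(enolexo)-exo-trig mode, the ketone C=O lying outside the new ring. The chain-bearing carbon (C6, B1) is created without facial bias in the Michael step, so 17 is racemic, while the ester-bearing carbon (C1, B2) stays epimerisable and settles trans to the chain, both groups equatorial, under thermodynamic control; both centres are erased later. The step needs regiocontrol over three enolisable sites: the acidity gap within 14 reserves C2 for the Michael step, and ring size does the rest, because only the benzyloxymethyl carbon lies six atoms from a carbonyl carbon, whereas the CH2 next to the aryl ketone could close only four-membered rings. A full equivalent of base keeps 15 as its C2 enolate, which shields the alkoxy ketone from retro-Claisen cleavage, and stores 17 as a stabilised enolate, which draws the reversible steps forward.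

Step 8
Reactants: 17 ethyl trans-3-(benzyloxy)-4-[4,5-bis(benzyloxy)-2-(3-methoxyphenethyl)phenyl]-6-(3-methoxyphenethyl)-2-oxocyclohex-3-ene-1-carboxylate
Product: 18 2-(benzyloxy)-3-[4,5-bis(benzyloxy)-2-(3-methoxyphenethyl)phenyl]-5-(3-methoxyphenethyl)cyclohex-2-en-1-one (racemic; R enantiomer drawn)
Conditions: LiCl, H2O, DMSO, 140 °C
Reagents that add atoms: none
Why: Krapcho dealkoxycarbonylation removes the ester of a β-keto ester under essentially neutral conditions, so the enone, the enol benzyl ether and the aryl ethers are untouched and no retro-Michael or retro-aldol pathway is opened by strong base.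

Step 9
Reactants: 18 2-(benzyloxy)-3-[4,5-bis(benzyloxy)-2-(3-methoxyphenethyl)phenyl]-5-(3-methoxyphenethyl)cyclohex-2-en-1-one
Product: 21 2-(benzyloxy)-3-[4,5-bis(benzyloxy)-2-(3-methoxyphenethyl)phenyl]-5-(3-methoxyphenethyl)phenol, via silyl dienol ether 19 (not isolated), via cross-conjugated dienone 20 (not isolated)
Conditions: LDA, TMSCl, THF, −78 °C; crude 19, then Pd(OAc)2 (1.1 equiv), MeCN, rt
Reagents that add atoms: chlorotrimethylsilane, C[Si](C)(C)Cl (its silyl group is carried by 19 only and is lost again before 21)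
Why: In this Saegusa–Ito dehydrogenation, kinetic deprotonation at C6 (B2) with in situ silylation gives 19, divalent palladium binds C6 on the face opposite the chain and hence syn to the C5–H, and β-hydride elimination gives dienone 20, the keto tautomer of phenol 21, which enolises at once and erases the last stereocentre without any free halogen or quinone oxidant near the electron-rich rings and bibenzyl CH2 groups.

Step 10
Reactants: 21 2-(benzyloxy)-3-[4,5-bis(benzyloxy)-2-(3-methoxyphenethyl)phenyl]-5-(3-methoxyphenethyl)phenol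
Product: 22 isoplagilin, 2′,5-bis[2-(3-methoxyphenyl)ethyl]-[1,1′-biphenyl]-2,3,4′,5′-tetrol
Conditions: H2 (1 atm), 10% Pd/C, EtOAc/MeOH (degassed), rt; filtration under argon
Reagents that add atoms: none
Why: Catalytic hydrogenolysis cleaves the three aryl benzyl ethers in one operation, while the aryl methyl ethers and the saturated chains are inert, and exclusion of air protects the two catechols.

Compound list
1 | 3,4-bis(benzyloxy)benzaldehyde | O=Cc1ccc(OCc2ccccc2)c(OCc2ccccc2)c1 | starting material
2 | 4,5-bis(benzyloxy)-2-bromobenzaldehyde | O=Cc1cc(OCc2ccccc2)c(OCc2ccccc2)cc1Br | intermediate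
3 | (3-methoxybenzyl)triphenylphosphonium chloride | COc1cccc(C[P+](c2ccccc2)(c2ccccc2)c2ccccc2)c1.[Cl-] | starting material
4 | (3-methoxybenzylidene)triphenylphosphorane | COc1cccc(C=P(c2ccccc2)(c2ccccc2)c2ccccc2)c1 | intermediate (not isolated)
5 | 1,2-bis(benzyloxy)-4-bromo-5-[2-(3-methoxyphenyl)ethenyl]benzene, E/Z mixture, geometry left open | COc1cccc(C=Cc2cc(OCc3ccccc3)c(OCc3ccccc3)cc2Br)c1 | intermediate
6 | 1,2-bis(benzyloxy)-4-bromo-5-[2-(3-methoxyphenyl)ethyl]benzene | COc1cccc(CCc2cc(OCc3ccccc3)c(OCc3ccccc3)cc2Br)c1 | intermediate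
7 | 3-methoxybenzyl chloride | COc1cccc(CCl)c1 | starting material
8 | allylmagnesium bromide | C=CC[Mg]Br | starting material
9 | 1-(but-3-en-1-yl)-3-methoxybenzene | C=CCCc1cccc(OC)c1 | intermediate
10 | N-methoxy-N-methylacrylamide | C=CC(=O)N(C)OC | starting material
11 | (E)-N-methoxy-5-(3-methoxyphenyl)-N-methylpent-2-enamide | COc1cccc(CC/C=C/C(=O)N(C)OC)c1 | intermediate
12 | [4,5-bis(benzyloxy)-2-(3-methoxyphenethyl)phenyl]lithium | [Li]c1cc(OCc2ccccc2)c(OCc2ccccc2)cc1CCc1cccc(OC)c1 | intermediate (not isolated)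
13 | (E)-1-[4,5-bis(benzyloxy)-2-(3-methoxyphenethyl)phenyl]-5-(3-methoxyphenyl)pent-2-en-1-one | COc1cccc(CC/C=C/C(=O)c2cc(OCc3ccccc3)c(OCc3ccccc3)cc2CCc2cccc(OC)c2)c1 | intermediate
14 | ethyl 4-(benzyloxy)-3-oxobutanoate | CCOC(=O)CC(=O)COCc1ccccc1 | starting material
15 | ethyl 2-(benzyloxyacetyl)-5-[4,5-bis(benzyloxy)-2-(3-methoxyphenethyl)phenyl]-3-(3-methoxyphenethyl)-5-oxopentanoate, diastereomer mixture, configuration left open | CCOC(=O)C(C(=O)COCc1ccccc1)C(CCc1cccc(OC)c1)CC(=O)c1cc(OCc2ccccc2)c(OCc2ccccc2)cc1CCc1cccc(OC)c1 | intermediate (not isolated)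
16 | ethyl 3-(benzyloxy)-4-[4,5-bis(benzyloxy)-2-(3-methoxyphenethyl)phenyl]-4-hydroxy-6-(3-methoxyphenethyl)-2-oxocyclohexane-1-carboxylate, diastereomer mixture, configuration left open | CCOC(=O)C1C(CCc2cccc(OC)c2)CC(O)(c2cc(OCc3ccccc3)c(OCc3ccccc3)cc2CCc2cccc(OC)c2)C(OCc2ccccc2)C1=O | intermediate (not isolated)
17 | ethyl trans-3-(benzyloxy)-4-[4,5-bis(benzyloxy)-2-(3-methoxyphenethyl)phenyl]-6-(3-methoxyphenethyl)-2-oxocyclohex-3-ene-1-carboxylate, racemic, (1S,6R) drawn | CCOC(=O)[C@H]1[C@H](CCc2cccc(OC)c2)CC(c2cc(OCc3ccccc3)c(OCc3ccccc3)cc2CCc2cccc(OC)c2)=C(OCc2ccccc2)C1=O | intermediate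
18 | 2-(benzyloxy)-3-[4,5-bis(benzyloxy)-2-(3-methoxyphenethyl)phenyl]-5-(3-methoxyphenethyl)cyclohex-2-en-1-one, racemic, (R) drawn | O=C1C[C@H](CCc2cccc(OC)c2)CC(c2cc(OCc3ccccc3)c(OCc3ccccc3)cc2CCc2cccc(OC)c2)=C1OCc1ccccc1 | intermediate
19 | {[6-(benzyloxy)-5-[4,5-bis(benzyloxy)-2-(3-methoxyphenethyl)phenyl]-3-(3-methoxyphenethyl)cyclohexa-1,5-dien-1-yl]oxy}trimethylsilane, racemic, same series as 18 | C[Si](C)(C)OC1=C[C@H](CCc2cccc(OC)c2)CC(c2cc(OCc3ccccc3)c(OCc3ccccc3)cc2CCc2cccc(OC)c2)=C1OCc1ccccc1 | intermediate (not isolated)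
20 | 2-(benzyloxy)-3-[4,5-bis(benzyloxy)-2-(3-methoxyphenethyl)phenyl]-5-(3-methoxyphenethyl)cyclohexa-2,5-dien-1-one | O=C1C=C(CCc2cccc(OC)c2)CC(c2cc(OCc3ccccc3)c(OCc3ccccc3)cc2CCc2cccc(OC)c2)=C1OCc1ccccc1 | intermediate (not isolated)
21 | 2-(benzyloxy)-3-[4,5-bis(benzyloxy)-2-(3-methoxyphenethyl)phenyl]-5-(3-methoxyphenethyl)phenol | COc1cccc(CCc2cc(O)c(OCc3ccccc3)c(-c3cc(OCc4ccccc4)c(OCc4ccccc4)cc3CCc3cccc(OC)c3)c2)c1 | intermediate
22 | isoplagilin, 2′,5-bis[2-(3-methoxyphenyl)ethyl]-[1,1′-biphenyl]-2,3,4′,5′-tetrol | COc1cccc(CCc2cc(O)c(O)c(-c3cc(O)c(O)cc3CCc3cccc(OC)c3)c2)c1 | target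

Total step count: 10.
Longest linear sequence: 8 steps (1, 2, 3, 6, 7, 8, 9 and 10, counted from compound 1). Steps 4 and 5 form the side branch.

Steps most likely to fail

1. Step 7.
- **Risk:** Closure onto the ortho-substituted, electron-rich aryl ketone may be slow and reversible, so the cascade could stall at the open-chain or ketol stage. Meanwhile ethoxide could cleave the benzyloxyacetyl group by retro-Claisen reaction, or the enone could drift out of conjugation.
- **Fallback:** The B5–ring C bond is made by Suzuki–Miyaura coupling of two finished arenes instead of building ring B. The fallback sets out from 6 and comes back at 22.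
- **Boronic acid:** Aryllithium 12, made from 6 as in step 6, is trapped with B(OiPr)3 and hydrolysed to [4,5-bis(benzyloxy)-2-(3-methoxyphenethyl)phenyl]boronic acid F1.
- **Ring B bromide:** Purchased 3-bromo-4,5-dihydroxybenzaldehyde F2 is benzylated (BnBr, K2CO3, DMF) to 3,4-bis(benzyloxy)-5-bromobenzaldehyde F3.
- **Coupling:** F1 and F3 are coupled (Pd(PPh3)4, Na2CO3, DME/H2O, 85 °C) to give 4′,5,5′,6-tetrakis(benzyloxy)-2′-[2-(3-methoxyphenyl)ethyl]biphenyl-3-carbaldehyde F4.
- **Chain extension:** Wittig reaction with ylide 4 gives 2,3,4′,5′-tetrakis(benzyloxy)-5-[2-(3-methoxyphenyl)ethenyl]-2′-[2-(3-methoxyphenyl)ethyl]biphenyl F5.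
- **Return:** H2 over Pd/C saturates the alkene and removes all four benzyl groups to give 22.

2. Step 9.
- **Risk:** Enolisation or silylation may be incomplete, the silyl ether may hydrolyse back to the ketone before palladation, or the electron-rich phenol may be oxidised further by divalent palladium.
- **Fallback:** A pericyclic elimination replaces the metal-mediated dehydrogenation. The fallback sets out from 18 and comes back at 21.
- **Sequence:** The lithium enolate (LDA, THF, −78 °C) is quenched with PhSeCl, anti to the chain, to give trans-2-(benzyloxy)-3-aryl-5-(3-methoxyphenethyl)-6-(phenylselanyl)cyclohex-2-en-1-one F6.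
- **Return:** H2O2/pyridine in CH2Cl2 at 0 °C gives the corresponding selenoxide F7. Its syn elimination across the cis C5–H gives dienone 20 and hence 21. The product is freed carefully of selenium before step 10.

3. Step 6.
- **Risk:** The basic aryllithium may remove a γ-proton of the unsaturated amide or add in conjugate fashion instead of at the carbonyl group. The liberated amine may also add to the enone during work-up.
- **Fallback:** Addition to a far more electrophilic aldehyde followed by oxidation replaces the acylation. The fallback sets out from 9 and 6 and comes back at 13.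
- **Sequence:** Cross-metathesis of 9 with crotonaldehyde (second-generation Grubbs catalyst, CH2Cl2, 40 °C) gives (E)-5-(3-methoxyphenyl)pent-2-enal F8.
- **Return:** Aryllithium 12 adds 1,2 at −78 °C to give racemic (E)-1-[4,5-bis(benzyloxy)-2-(3-methoxyphenethyl)phenyl]-5-(3-methoxyphenyl)pent-2-en-1-ol F9, and MnO2 in CH2Cl2 oxidises this doubly activated alcohol to 13.

Further compounds
F1 | step 7 | [4,5-bis(benzyloxy)-2-(3-methoxyphenethyl)phenyl]boronic acid | COc1cccc(CCc2cc(OCc3ccccc3)c(OCc3ccccc3)cc2B(O)O)c1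
F2 | step 7 | 3-bromo-4,5-dihydroxybenzaldehyde (purchased) | O=Cc1cc(O)c(O)c(Br)c1
F3 | step 7 | 3,4-bis(benzyloxy)-5-bromobenzaldehyde | O=Cc1cc(OCc2ccccc2)c(OCc2ccccc2)c(Br)c1
F4 | step 7 | 4′,5,5′,6-tetrakis(benzyloxy)-2′-[2-(3-methoxyphenyl)ethyl]biphenyl-3-carbaldehyde | COc1cccc(CCc2cc(OCc3ccccc3)c(OCc3ccccc3)cc2-c2cc(C=O)cc(OCc3ccccc3)c2OCc2ccccc2)c1
F5 | step 7 | 2,3,4′,5′-tetrakis(benzyloxy)-5-[2-(3-methoxyphenyl)ethenyl]-2′-[2-(3-methoxyphenyl)ethyl]biphenyl (E/Z mixture) | COc1cccc(C=Cc2cc(OCc3ccccc3)c(OCc3ccccc3)c(-c3cc(OCc4ccccc4)c(OCc4ccccc4)cc3CCc3cccc(OC)c3)c2)c1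
F6 | step 9 | trans-2-(benzyloxy)-3-[4,5-bis(benzyloxy)-2-(3-methoxyphenethyl)phenyl]-5-(3-methoxyphenethyl)-6-(phenylselanyl)cyclohex-2-en-1-one (racemic) | c1ccc(cc1)[Se][C@H]1[C@H](CCc2cccc(OC)c2)CC(c2cc(OCc3ccccc3)c(OCc3ccccc3)cc2CCc2cccc(OC)c2)=C(OCc2ccccc2)C1=O
F7 | step 9 | selenoxide of F6 (configuration at selenium left open) | O=[Se](c1ccccc1)[C@H]1[C@H](CCc2cccc(OC)c2)CC(c2cc(OCc3ccccc3)c(OCc3ccccc3)cc2CCc2cccc(OC)c2)=C(OCc2ccccc2)C1=O
F8 | step 6 | (E)-5-(3-methoxyphenyl)pent-2-enal | COc1cccc(CC/C=C/C=O)c1
F9 | step 6 | (E)-1-[4,5-bis(benzyloxy)-2-(3-methoxyphenethyl)phenyl]-5-(3-methoxyphenyl)pent-2-en-1-ol (racemic) | COc1cccc(CC/C=C/C(O)c2cc(OCc3ccccc3)c(OCc3ccccc3)cc2CCc2cccc(OC)c2)c1
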